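The numbers in the tables stem from a simulated flask for substances that don't exist.

Two questions stood on this flask: how much target there is, and how near saturation the dissolved gas is. Solid substrate and protic impurity were stirred under a held gas phase, and three earlier runs gave target.

| setting | Saturday's | Wednesday's | Monday's | flask |
|---|---|---|---|---|
| solid substrate | 0.75 M | 1.1 M | 1.5 M | 1.5 M |
| gas phase | 58 mM (held) | 58 mM (held) | 58 mM (held) | 58 mM (held) |
| protic impurity | 1.5 M | 1.5 M | 0.75 M | 1.50 M |
| remark | run made earlier | run made earlier | run made earlier |  |
| time |  |  |  | 4.0 h |

| run | time / h | target / % |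
|---|---|---|
| Saturday's | 0.250 | 0.1 |
| Saturday's | 0.667 | 3.6 |
| Saturday's | 1.33 | 10.1 |
| Saturday's | 2.00 | 14.9 |
| Saturday's | 3.00 | 21.4 |
| Saturday's | 4.00 | 25.5 |
| Saturday's | 5.00 | 27.2 |
| Wednesday's | 0.417 | 1.4 |
| Wednesday's | 0.667 | 2.6 |
| Wednesday's | 0.833 | 3.9 |
| Wednesday's | 1.33 | 6.5 |
| Wednesday's | 2.00 | 10.8 |
| Wednesday's | 3.00 | 13.6 |
| Wednesday's | 5.00 | 18.8 |
| Monday's | 1.00 | 3.5 |
| Monday's | 2.00 | 7.4 |
| Monday's | 3.00 | 10.3 |
| Monday's | 4.00 | 11.7 |
| Monday's | 5.00 | 14.0 |

(readings scatter by 0.5 percentage points)

* how much target there is at 4.0 h, in percent of the solid substrate charged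
* concentration of dissolved gas in solution at 4.0 h, in percent of saturation

- solid, in amounts per volume of the solution: solid substrate
- the numbers in the tables scatter with a standard deviation of 0.5 percentage points
- at the start none of the gas phase is in solution
- at the start none of the solid substrate is in solution

The readings looked contradictory. At 4.00 h, Saturday's run stood at 25.5% and Monday's at 11.7%, so Saturday's had twice the yield with half the solid substrate. But a percentage is divided by the charge, so I multiplied the charge back in. That gave c(target) of 0.191 M for Saturday's and 0.175 M for Monday's. The two nearly agreed. At 5.00 h, the three runs gave 0.204 M, 0.207 M and 0.210 M, though Monday's had half the impurity. Over these charges and at these two times, c(target) looked zero order in the solid charge.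

So I froze the mean of the two readings at 4.00 h, 0.183 M, as the charge-free level of c(target) at that time. Divided by this flask's 1.5 M, it gave 12.2%. I made no reckoning of the second question, since the tables hold no reading of dissolved gas.

The forecast, slightly above mine, gave 12.3% and 75%: “The three runs agree once converted to absolute concentration of target”.

The flask gave 12.5% of target, and its dissolved gas stood at 58.9% of saturation.

    gas phase ⇌ dissolved gas, rate k1*(csat - [dissolved gas]) (kL = 12.0 /h)
    starting material + dissolved gas → target (k = 28.0 /M/h)
    dissolved gas + target → over-reacted product (k = 18.0 /M/h)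
    dissolved gas + protic impurity → quenched reagent (k = 0.690 /M/h)
    solid substrate ⇌ starting material, rate k5*(cs5 - [starting material]) while solid is left; crystals form when [starting material] > cs5 (solubility = 0.960 M, k = 0.180 /h)

That yield is 0.188 M of target, close to the level 0.183 M, and this flask still held 59.2% of its solid substrate at 4.00 h. In the neighbour flask with 0.38 M of solid substrate, the level gives 48.2%. That neighbour flask gave less, 25.6%, and its solid substrate stood at 0% at 4.00 h.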